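**Retrosynthesis**
- Terpecurcumin B comes from a Pabon-type aldol condensation, which is the late C–C coupling. It joins the terpenyl vanillyl ether aldehyde (C23) to boron-chelated feruloylacetone (C13).
- The aldehyde comes from Mitsunobu inversion at C6 of a cis-configured cyclohexenol acetate with vanillin, and vanillin is built from catechol.
- The cyclohexene ring forms by RCM of a vinyl ketone/isopropenyl diene. C4 is then equilibrated, C3 is set by Luche reduction, and C6 is set by the epoxide chirality.
- The diene comes from a transient γ-lactone. The lactone forms by alkylating ethyl (S)-citronellate (Cu-catalysed asymmetric conjugate addition) with (S)-2-isopropenyloxirane (HKR).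

Ring order: the two aryl rings come from catechol, then the γ-lactone forms (step 11), then the cyclohexene forms by RCM (step 15).

Assumption: ring C4 is left undefined in 15–19 (epimeric mixture) and is fixed in step 16. The β-diketone is drawn as the enol tautomer, as in the target.

---

**Step 1**
Reactants: 1 catechol
Product: 2 guaiacol (2-methoxyphenol)
Conditions: Me2SO4 (1 equiv), NaOH (1 equiv), H2O, 0 °C→rt
Reagents that add atoms: dimethyl sulfate, COS(=O)(=O)OC
Why: Williamson mono-O-methylation of the mono-phenoxide; veratrole and unreacted catechol are removed and the catechol recycled.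

**Step 2**
Reactants: 2 guaiacol
Product: 3 2-hydroxy-2-(4-hydroxy-3-methoxyphenyl)acetic acid (vanillylmandelic acid, racemic)
Conditions: glyoxylic acid (aq.), NaOH, H2O, rt
Reagents that add atoms: glyoxylic acid, O=CC(=O)O
Why: Electrophilic hydroxyalkylation of the phenoxide with glyoxylic acid occurs para to O⁻, placing the C1 unit para to the phenol.

**Step 3**
Reactants: 3
Product: 4 vanillin (4-hydroxy-3-methoxybenzaldehyde)
Conditions: O2 (air), cat. Cu(OH)2, aq. NaOH, 90 °C; then H3O+
Reagents that add atoms: none
Why: Cu-catalysed oxidative decarboxylation of the mandelic acid to the aldehyde.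

**Step 4**
Reactants: 4 vanillin
Product: 5 dehydrozingerone, (3E)-4-(4-hydroxy-3-methoxyphenyl)but-3-en-2-one
Conditions: acetone (excess), aq. NaOH, rt; then H3O+
Reagents that add atoms: acetone, CC(C)=O
Why: Claisen–Schmidt aldol condensation gives the E-enone.

**Step 5**
Reactants: 5
Product: 6 feruloylacetone, (1E)-1-(4-hydroxy-3-methoxyphenyl)hex-1-ene-3,5-dione
Conditions: NaH (3.5 equiv), EtOAc, THF, 0→65 °C; then H3O+
Reagents that add atoms: ethyl acetate, CCOC(C)=O
Why: Claisen condensation of the methyl-ketone enolate with EtOAc gives the β-diketone; the phenol is masked as its phenoxide.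

**Step 6**
Reactants: 6
Product: 7 [feruloylacetonato-κ²O,O′]dibutoxyboron (boron chelate)
Conditions: B(OBu)3, EtOAc, 70 °C; crude used directly
Reagents that add atoms: tributyl borate, CCCCOB(OCCCC)OCCCC
Why: Chelation to boron protects the central C–H and activates the acetyl CH3 for the Pabon condensation.

**Step 7**
Reactants: 8 5-bromo-2-methylpent-2-ene
Product: 9 (4-methylpent-3-en-1-yl)magnesium bromide
Conditions: Mg turnings, cat. I2, THF, 40 °C
Reagents that add atoms: magnesium, [Mg]
Why: Oxidative insertion gives the homoallyl Grignard; the trisubstituted alkene is untouched.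

**Step 8**
Reactants: 10 ethyl (E)-crotonate; 9
Product: 11 ethyl (3S)-3,7-dimethyloct-6-enoate (ethyl (S)-citronellate)
Conditions: CuBr·SMe2 (5 mol%), Josiphos-type ligand (6 mol%, enantiomer chosen to give S), t-BuOMe, −78 °C
Reagents that add atoms: none
Why: Cu-catalysed asymmetric conjugate addition of the Grignard sets the side-chain methyl stereocentre (C7, S) by ligand control.

**Step 9**
Reactants: 12 methacrolein
Product: 13 (±)-2-(prop-1-en-2-yl)oxirane
Conditions: Me3S⁺ I⁻, NaH, DMSO/THF, 0 °C→rt
Reagents that add atoms: trimethylsulfonium iodide, C[S+](C)C.[I-]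
Why: Corey–Chaykovsky methylenation adds the sulfonium ylide to the C=O (1,2-addition) to give the vinyl epoxide.

**Step 10**
Reactants: 13
Product: 14 (2S)-2-(prop-1-en-2-yl)oxirane
Conditions: (salen)Co(III)OAc (0.5 mol%, enantiomer chosen to leave the S epoxide), H2O (0.55 equiv), rt, 18 h; vacuum transfer
Reagents that add atoms: none (the water ends up in the diol of the discarded enantiomer)
Why: Jacobsen hydrolytic kinetic resolution leaves the S epoxide, which fixes C6.

**Step 11**
Reactants: 11; 14
Product: 15 (5R)-3-[(2S)-6-methylhept-5-en-2-yl]-5-(prop-1-en-2-yl)oxolan-2-one (C3 epimeric mixture)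
Conditions: LDA, THF, −78 °C; then 14, −78→25 °C
Reagents that add atoms: none (EtOH is lost)
Why: The lithium ester enolate opens the epoxide by SN2 at the unhindered CH2 (C4–C5 bond), and the alkoxide lactonises; the C6–O bond is untouched so C6 is retained (R), while C4 forms as an epimeric mixture.

**Step 12**
Reactants: 15
Product: 16 (4R)-4-hydroxy-N-methoxy-N,5-dimethyl-2-[(2S)-6-methylhept-5-en-2-yl]hex-5-enamide
Conditions: MeNH(OMe)·HCl, AlMe3, CH2Cl2, 0 °C→rt
Reagents that add atoms: N,O-dimethylhydroxylamine, CNOC
Why: Weinreb–Basha aminolysis opens the lactone to the hydroxy Weinreb amide without touching C6.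

**Step 13**
Reactants: 16
Product: 17 the C4-O-TBS ether of 16, (4R)-4-[(tert-butyldimethylsilyl)oxy]-N-methoxy-N,5-dimethyl-2-[(2S)-6-methylhept-5-en-2-yl]hex-5-enamide
Conditions: TBSOTf, 2,6-lutidine, CH2Cl2, −78→0 °C
Reagents that add atoms: tert-butyldimethylsilyl triflate, CC(C)(C)[Si](C)(C)OS(=O)(=O)C(F)(F)F
Why: Silylation protects the secondary allylic alcohol against the Grignard, Ru and hydride steps.

**Step 14**
Reactants: 17
Product: 18 (6R)-6-(TBSO)-7-methyl-4-[(2S)-6-methylhept-5-en-2-yl]octa-1,7-dien-3-one
Conditions: CH2=CHMgBr (1.3 equiv), THF, −20→0 °C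
Reagents that add atoms: vinylmagnesium bromide, C=C[Mg]Br
Why: Weinreb acylation gives the vinyl ketone through a stable chelated intermediate with no over-addition.

**Step 15**
Reactants: 18
Product: 19 (4R)-4-(TBSO)-3-methyl-6-[(2S)-6-methylhept-5-en-2-yl]cyclohex-2-en-1-one (C6 epimeric mixture)
Conditions: Hoveyda–Grubbs II (5 mol%), p-benzoquinone (10 mol%), toluene (5 mM), 60 °C
Reagents that add atoms: none (ethylene is lost)
Why: Ring-closing metathesis joins the vinyl ketone and the isopropenyl group to form the trisubstituted C1=C2 enone, ring 1.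

**Step 16**
Reactants: 19
Product: 20 (4R,6R)-4-(TBSO)-3-methyl-6-[(2S)-6-methylhept-5-en-2-yl]cyclohex-2-en-1-one (4,6-cis)
Conditions: DBU (0.3 equiv), toluene, 60 °C; chromatographic separation, trans isomer recycled
Reagents that add atoms: none
Why: Base epimerisation of the α′-stereocentre (C4 of the terpene numbering) converges the mixture on the 1,3-cis isomer, which is needed so that the later Mitsunobu inversion puts the ArO group trans to the side chain.

**Step 17**
Reactants: 20
Product: 21 (1R,4R,6R)-4-(TBSO)-3-methyl-6-[(2S)-6-methylhept-5-en-2-yl]cyclohex-2-en-1-ol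
Conditions: NaBH4, CeCl3·7H2O, MeOH, −78→−30 °C
Reagents that add atoms: none (hydride only)
Why: Luche 1,2-reduction gives the allylic alcohol, with axial hydride delivery syn to the adjacent equatorial side chain, so C3–OH is trans to C4 (R).

**Step 18**
Reactants: 21
Product: 22 the acetate of 21, (1R,4R,6R)-4-(TBSO)-3-methyl-6-[(2S)-6-methylhept-5-en-2-yl]cyclohex-2-en-1-yl acetate
Conditions: Ac2O, DMAP, pyridine, CH2Cl2, rt
Reagents that add atoms: acetic anhydride, CC(=O)OC(C)=O
Why: Acetylation protects C3–OH orthogonally to the TBS group.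

**Step 19**
Reactants: 22
Product: 23 the C4-free alcohol, (1R,4R,6R)-4-hydroxy-3-methyl-6-[(2S)-6-methylhept-5-en-2-yl]cyclohex-2-en-1-yl acetate
Conditions: HF·pyridine, pyridine/THF, 0 °C→rt
Reagents that add atoms: none
Why: Fluoride removes the silyl ether and leaves the acetate, unmasking the C6-OH cis to the side chain.

**Step 20**
Reactants: 23; 4 vanillin
Product: 24 (1R,4S,6R)-4-(4-formyl-2-methoxyphenoxy)-3-methyl-6-[(2S)-6-methylhept-5-en-2-yl]cyclohex-2-en-1-yl acetate
Conditions: PPh3, DIAD, THF, 0 °C→rt
Reagents that add atoms: none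
Why: Mitsunobu SN2 etherification of the acidic phenol inverts C6, giving the required trans ArO/side-chain relationship (C6 becomes S).

**Step 21**
Reactants: 24
Product: 25 4-{[(1S,4R,5R)-4-hydroxy-2-methyl-5-[(2S)-6-methylhept-5-en-2-yl]cyclohex-2-en-1-yl]oxy}-3-methoxybenzaldehyde
Conditions: K2CO3, MeOH, rt
Reagents that add atoms: none
Why: Mild transesterification removes the acetate; the aryl aldehyde and the allylic aryl ether are stable and no stereocentre is touched.

**Step 22**
Reactants: 25; 7
Product: 26 Terpecurcumin B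
Conditions: n-BuNH2 (cat.), B(OBu)3, EtOAc, 50 °C, 24 h; then 1 M aq. AcOH, 40 °C
Reagents that add atoms: none
Why: Pabon-type Knoevenagel/aldol condensation of the chelated acetyl CH3 with the aldehyde forms the E-enone and the keto-enol diketone, and mild acid hydrolysis releases the free β-diketone without ionising the allylic alcohol or ether.

---

**Compound list**

| No. | Name | SMILES | Role |
|---|---|---|---|
| 1 | catechol | Oc1ccccc1O | starting material |
| 2 | guaiacol | COc1ccccc1O | intermediate |
| 3 | vanillylmandelic acid (racemic) | COc1cc(C(O)C(=O)O)ccc1O | intermediate |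
| 4 | vanillin | COc1cc(C=O)ccc1O | intermediate |
| 5 | dehydrozingerone | COc1cc(/C=C/C(C)=O)ccc1O | intermediate |
| 6 | feruloylacetone | COc1cc(/C=C/C(=O)CC(C)=O)ccc1O | intermediate |
| 7 | feruloylacetonato dibutoxyboron chelate | COc1cc(/C=C/C2=[O+][B-](OCCCC)(OCCCC)OC(C)=C2)ccc1O | intermediate |
| 8 | 5-bromo-2-methylpent-2-ene | CC(C)=CCCBr | starting material |
| 9 | (4-methylpent-3-en-1-yl)magnesium bromide | CC(C)=CCC[Mg]Br | intermediate |
| 10 | ethyl (E)-crotonate | C/C=C/C(=O)OCC | starting material |
| 11 | ethyl (3S)-3,7-dimethyloct-6-enoate | CCOC(=O)C[C@@H](C)CCC=C(C)C | intermediate |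
| 12 | methacrolein | C=C(C)C=O | starting material |
| 13 | (±)-2-isopropenyloxirane | C=C(C)C1CO1 | intermediate |
| 14 | (2S)-2-isopropenyloxirane | C=C(C)[C@H]1CO1 | intermediate |
| 15 | γ-lactone (C3 epimeric) | C=C(C)[C@H]1CC([C@@H](C)CCC=C(C)C)C(=O)O1 | intermediate |
| 16 | hydroxy Weinreb amide | C=C(C)[C@H](O)CC(C(=O)N(C)OC)[C@@H](C)CCC=C(C)C | intermediate |
| 17 | TBS ether Weinreb amide | C=C(C)[C@H](O[Si](C)(C)C(C)(C)C)CC(C(=O)N(C)OC)[C@@H](C)CCC=C(C)C | intermediate |
| 18 | vinyl ketone diene | C=C(C)[C@H](O[Si](C)(C)C(C)(C)C)CC(C(=O)C=C)[C@@H](C)CCC=C(C)C | intermediate |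
| 19 | cyclohexenone (C6 epimeric) | CC(C)(C)[Si](C)(C)O[C@@H]1CC([C@@H](C)CCC=C(C)C)C(=O)C=C1C | intermediate |
| 20 | cis-cyclohexenone | CC(C)(C)[Si](C)(C)O[C@@H]1C[C@H]([C@@H](C)CCC=C(C)C)C(=O)C=C1C | intermediate |
| 21 | allylic alcohol TBS ether | CC(C)(C)[Si](C)(C)O[C@@H]1C[C@H]([C@@H](C)CCC=C(C)C)[C@@H](O)C=C1C | intermediate |
| 22 | acetate TBS ether | CC(C)(C)[Si](C)(C)O[C@@H]1C[C@H]([C@@H](C)CCC=C(C)C)[C@@H](OC(C)=O)C=C1C | intermediate |
| 23 | hydroxy acetate | O[C@@H]1C[C@H]([C@@H](C)CCC=C(C)C)[C@@H](OC(C)=O)C=C1C | intermediate |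
| 24 | aryl ether acetate | COc1cc(C=O)ccc1O[C@H]1C[C@H]([C@@H](C)CCC=C(C)C)[C@@H](OC(C)=O)C=C1C | intermediate |
| 25 | terpenyl vanillyl ether aldehyde | COc1cc(C=O)ccc1O[C@H]1C[C@H]([C@@H](C)CCC=C(C)C)[C@@H](O)C=C1C | intermediate |
| 26 | Terpecurcumin B | COc1cc(/C=C/C(=O)/C=C(O)/C=C/c2ccc(O[C@H]3C[C@H]([C@@H](C)CCC=C(C)C)[C@@H](O)C=C3C)c(OC)c2)ccc1O | target |

---

**Totals:** 22 steps in total; longest linear sequence 14 steps (steps 9→10→11→…→22; steps 7→8→11→…→22 is equally long).

**Three steps most likely to fail**
1. **Step 11 (vinyl epoxide alkylation):** competing SN2′/allylic attack, and poor C4 diastereoselectivity (the latter is tolerated because C4 is equilibrated later). Fallback: use (R)-benzyl glycidyl ether instead of the vinyl epoxide, then install the isopropenyl group by oxidation, MeMgBr addition, oxidation and Wittig methylenation before the vinyl addition.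
2. **Step 15 (RCM):** the hindered 1,1-disubstituted alkene may lose to the prenyl alkene, giving a seven-membered enone or oligomers. Fallback: carry the side chain as a saturated protected 4-hydroxybutyl group and form the CH=CMe2 alkene at the end by oxidation and isopropylidene Wittig.
3. **Step 16 (C4 equilibration, with Luche selectivity in step 17):** the cis isomer may not be the thermodynamic major, and C3 selectivity may be low. Fallback: use the (R)-epoxide to build the 4,6-trans enone, then convert the C6 alcohol to a carbonate and use Pd-catalysed allylic etherification with vanillin (net retention) in place of the Mitsunobu step.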